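In the zeta run Q was charged beyond the E: E read 0% at the first reading (2.50 h) and D stayed between 36.2% and 37.5% over 5 readings with no trend, so I replaced that curve by its mean, 36.9%. With E at 0% in zeta, I called this mean the split s, the share of the used E that stands as D once the readings have gone flat, and I counted the remainder as J, which the runs did not read. The replacement cost little, since a scatter of 0.5 percentage points on a single reading leaves about 0.22 points on a mean of 5.

| setting | theta | zeta | alpha | flask |
|---|---|---|---|---|
| E | 0.40 M (fed, over 12 min) | 0.40 M (fed, over 12 min) | 0.80 M (fed, over 12 min) | 0.40 M (fed, over 12 min) |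
| Q | 0.20 M | 0.78 M | 0.392 M | 0.392 M |
| remark | run made earlier; the fed solution adds 0.10 times the starting volume | run made earlier; the fed solution adds 0.10 times the starting volume | run made earlier; the fed solution adds 0.10 times the starting volume | the fed solution adds 0.10 times the starting volume |
| time |  |  |  | 25 h |

- theta (time / h: E / %, D / %): 2.50: 50.0, 19.0; 5.00: 49.9, 18.1; 8.00: 50.0, 17.9; 15.0: 50.2, 18.9; 30.0: 50.2, 18.9
- zeta (time / h: E / %, D / %): 2.50: 0, 37.3; 5.00: 0, 36.2; 8.00: 0.4, 37.5; 15.0: 0, 36.6; 30.0: 0.3, 36.9
- alpha (time / h: E / %, D / %): 6.00: 51.5, 18.9; 12.0: 50.6, 17.0; 20.0: 51.7, 18.2; 25.0: 51.6, 18.9; 30.0: 51.3, 17.9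

(readings scatter by 0.5 percentage points)

- charges are per starting volume, the dose included; the dosed solution carries all of it
- the reaction counts as stopped when no species that holds the E changes by six tenths of a point or more over the second half of the time

1. at 25 h, what has stopped the reaction, if anything has (it is still moving / all of E has reacted / Q has run out first / forward and back rates have come level)
2. share of the E used up at 25 h
3. D at 25 h, in percent of the E charged
4. J at 25 h, in percent of the E charged

The second quantity I needed was the ceiling L, the charge of Q over the charge of E, because E and Q went one to one: theta had used 50.0% of its E at the first reading against a ratio of 50.0%, and alpha about 48.7% against 49.0%. This makes Q the limiting reagent in both. Theta's mean D over its ceiling gave 37.1%, a reading within the scatter of s. For the flask L is 98.0%, so I reckoned D at 36.2%, J at 61.8% and E left at 2.00%. The point to watch in the flask is that last E reading, since its excess of E over Q is 0.00800 M against 0.200 M in theta, and a higher E at 25 h would mean an unfinished tail.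

The forecast said Q has run out first, with conversion 97.9%, D 36.2% and J 61.7%, and its caution was “The near-equimolar tail is slow”; its J differs from mine by 0.14 points. The flask gave Q has run out first, with 0% of the charge of Q left at 25.0 h, conversion 98.0%, D 36.3% and J 61.7%.

    E + Q → D (k = 0.199 L mol⁻¹ s⁻¹)
    D ⇌ J (K = 1.70, k = 8.88 × 10⁻⁴ s⁻¹)

The relaxation half-life of D and J together, 0.137 h, was short against the 25 h of the flask, and D, which stood at 66.8% at the end of the feed, had come to 36.3% by 12.5 h. The result over the used E makes 37.0%, beside s at 36.9%. In a neighbour flask, like this one but with 0.24 M of Q, s times its ceiling of 60.0% gives 22.1%, and that neighbour held D at 22.2%.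

The readings are calculated from invented constants.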